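**Plan**

- Retrosynthetic cuts: (1) the phenol O–Si bond and the aryl–C bond of the styrene, which is treated as an aryl alkyne (Sonogashira) whose triple bond gives the E alkene by trans-hydroalumination; (2) the ring bond C8a–C1 together with the C2–H bond, which unravels the 1,3-diol across C1 to an α-hydroxy trans-epoxide on a 5,6-dimethoxyindan-1-ol; (3) the indane C1–C(sp) bond, back to 5,6-dimethoxy-1-indanone and a C4 diyne.
- Enabling feature: C1 is benzylic and lies between two carbinol carbons (C2 in the ring, C1' in the side chain), the 1,3-diol pattern of a 2-tetralone aldol. Its aromatic neighbour C8a stands para to the C6 methoxy group, so C8a can shift 1,2 from the carbinol carbon of an indanol onto an adjacent epoxide carbon.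
- Forward order: the benzene ring and a five-membered carbocycle are bought as the indanone; the C4 chain is added, reduced to the E enyne and epoxidised; the five-membered ring is then enlarged by one carbon to the six-membered ring of the tetralin; the phenol ring is joined last.
- Stereochemistry: one catalytic event (Shi epoxidation) fixes the trans-epoxide. In the key step C1 arises with inversion, C1' keeps its epoxide C–O bond, and C2 follows by intramolecular anti-1,3 hydride delivery. The E alkene comes from trans-hydroalumination.

Key step: step 4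

Remark: 10 is taken as purchasable (otherwise one silylation of 4-iodophenol), and 6 is carried as the pair of carbinol epimers because that carbon loses its stereochemistry in step 4.

**Step 1**
Reactants: 1 5,6-dimethoxy-2,3-dihydro-1H-inden-1-one; 2 1,4-bis(trimethylsilyl)buta-1,3-diyne
Product: 4 rac-5,6-dimethoxy-1-[4-(trimethylsilyl)buta-1,3-diyn-1-yl]-2,3-dihydro-1H-inden-1-ol, via lithium trimethylsilylbutadiynide 3 (not isolated)
Conditions: 2 (1.3 equiv), MeLi·LiBr (1.25 equiv), THF, 0 °C to rt; then 1, THF, −78 to 0 °C; then H2O
Reagents that add atoms: none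
Why: Methyllithium cleaves one C–Si bond of 2 (monodesilylation to the lithium diynide), and 1,2-addition of this weakly basic acetylide to the ketone of 1 (acetylide addition to a carbonyl group) should give the tertiary propargylic alcohol as a racemate, which suffices because this carbon becomes the trigonal C2 in step 4.

**Step 2**
Reactants: 4 rac-5,6-dimethoxy-1-[4-(trimethylsilyl)buta-1,3-diyn-1-yl]-2,3-dihydro-1H-inden-1-ol
Product: 5 rac-5,6-dimethoxy-1-[(1E)-4-(trimethylsilyl)but-1-en-3-yn-1-yl]-2,3-dihydro-1H-inden-1-ol
Conditions: LiAlH4 (1.5 equiv), THF, 0 °C to rt; then H2O, aq. NaOH (Fieser work-up); Et3N-deactivated SiO2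
Reagents that add atoms: none
Why: The alkoxyaluminate formed at the tertiary hydroxyl delivers hydride intramolecularly to the adjacent triple bond (trans-hydroalumination of a propargylic alcohol with LiAlH4), so only the proximal alkyne should be reduced, the alkene is E after protonolysis, and the distal silyl alkyne is untouched.

**Step 3**
Reactants: 5 rac-5,6-dimethoxy-1-[(1E)-4-(trimethylsilyl)but-1-en-3-yn-1-yl]-2,3-dihydro-1H-inden-1-ol
Product: 6 5,6-dimethoxy-1-{(2S,3R)-3-[(trimethylsilyl)ethynyl]oxiran-2-yl}-2,3-dihydro-1H-inden-1-ol (both epimers at the carbinol carbon, one epoxide configuration)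
Conditions: D-fructose-derived Shi ketone (1,2:4,5-di-O-isopropylidene-β-D-erythro-2,3-hexodiulo-2,6-pyranose, 0.3 equiv), KHSO5 (as 2KHSO5·KHSO4·K2SO4), K2CO3, Bu4NHSO4 (cat.), aq. Na2B4O7 buffer with Na2H2(EDTA), pH 10.5, MeCN–CH2(OMe)2, 0 °C
Reagents that add atoms: potassium peroxymonosulfate KHSO5, [K+].[O-]S(=O)(=O)OO
Why: Shi asymmetric epoxidation: the dioxirane formed in situ from the ketone transfers oxygen to the trans alkene of the enyne through the spiro transition state, in the facial sense that gives (R,R)-epoxides from trans-disubstituted alkenes, which corresponds to the (2S,3R) oxirane here, so the catalyst and not the racemic carbinol should set both epoxide centres while alkyne and arene stay inert.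

**Step 4**
Reactants: 6 5,6-dimethoxy-1-{(2S,3R)-3-[(trimethylsilyl)ethynyl]oxiran-2-yl}-2,3-dihydro-1H-inden-1-ol
Product: 8 (1S)-1-[(1S,2R)-2-hydroxy-6,7-dimethoxy-1,2,3,4-tetrahydronaphthalen-1-yl]-3-(trimethylsilyl)prop-2-yn-1-yl 2-methylpropanoate, via β-hydroxy ketone 7 (not isolated)
Conditions: SmI2 (0.3 equiv), i-PrCHO (5 equiv), ClCH2CH2Cl–THF, −10 °C to rt
Reagents that add atoms: 2-methylpropanal, CC(C)C=O
Why: Trivalent samarium species formed from SmI2 and the aldehyde bind the carbinol and epoxide oxygens of 6, the epoxide C–O bond at the carbon next to the carbinol breaks while the aromatic carbon C7a shifts from the carbinol carbon to that carbon (semipinacol rearrangement of an α-hydroxy epoxide), and the resulting samarium aldolate of 7 adds the aldehyde to a hemiacetal that passes its hydride to the new ketone (Evans–Tishchenko reduction). The closest known reaction type is the SmI2-catalysed tandem semipinacol rearrangement/Tishchenko reduction of α-hydroxy epoxides, together with the Suzuki–Tsuchihashi rearrangement of 2,3-epoxy alcohols to aldols. The six-membered ring is not closed end to end but grows out of the five-membered ring of the indanol by a one-carbon ring expansion, a 1,2-aryl shift through a three-membered, phenonium-like bridged transition state in which the epoxide carbon is inserted between C7a and the carbinol carbon. C1 is formed with inversion because the aryl carbon enters anti to the leaving epoxide oxygen, C1' keeps the C–O bond set in step 3 (trans-epoxide gives the anti aldol), and C2 is set by hydride transfer inside a chair six-membered transition state with the alkynyl and aryl substituents equatorial, which gives the 1,3-anti diol and places the C2 hydroxyl cis to the side chain. The step needs aryl migration in preference to CH2 migration, secured by the C5 methoxy group para to C7a, opening of the carbinol-side C–O bond in preference to the propargylic one, secured by aryl participation and by the electron-poor silylalkynyl group, and no epimerisation of the acidic benzylic C1 of 7, secured because the ketone is reduced in the same flask as it forms. Both carbinol epimers of 6 converge, since that carbon becomes the trigonal C2 of 7.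

**Step 5**
Reactants: 8 (1S)-1-[(1S,2R)-2-hydroxy-6,7-dimethoxy-1,2,3,4-tetrahydronaphthalen-1-yl]-3-(trimethylsilyl)prop-2-yn-1-yl 2-methylpropanoate
Product: 9 (1S,2R)-1-[(1S)-1-hydroxyprop-2-yn-1-yl]-6,7-dimethoxy-1,2,3,4-tetrahydronaphthalen-2-ol
Conditions: K2CO3 (0.5 equiv), MeOH, rt
Reagents that add atoms: none
Why: Methoxide generated in methanol should cleave the C(sp)–Si bond (protodesilylation of an alkynylsilane) and transesterify the isobutyrate, wherever a 1,3-acyl shift may have placed it (base-catalysed methanolysis), in one operation, and no stereocentre is at risk because no carbonyl group remains next to C1.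

**Step 6**
Reactants: 9 (1S,2R)-1-[(1S)-1-hydroxyprop-2-yn-1-yl]-6,7-dimethoxy-1,2,3,4-tetrahydronaphthalen-2-ol; 10 tert-butyl(4-iodophenoxy)dimethylsilane
Product: 11 (1S,2R)-1-[(1S)-3-(4-{[tert-butyl(dimethyl)silyl]oxy}phenyl)-1-hydroxyprop-2-yn-1-yl]-6,7-dimethoxy-1,2,3,4-tetrahydronaphthalen-2-ol
Conditions: Pd(PPh3)2Cl2 (3 mol %), CuI (6 mol %), Et3N, THF, rt, degassed
Reagents that add atoms: none
Why: Sonogashira coupling: oxidative addition of the aryl iodide to zerovalent palladium, transmetalation from the copper acetylide and reductive elimination should give the aryl alkyne, and the free hydroxyls and the aryl silyl ether are tolerated under amine base at room temperature.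

**Step 7**
Reactants: 11 (1S,2R)-1-[(1S)-3-(4-{[tert-butyl(dimethyl)silyl]oxy}phenyl)-1-hydroxyprop-2-yn-1-yl]-6,7-dimethoxy-1,2,3,4-tetrahydronaphthalen-2-ol
Product: 12 (1S,2R)-1-[(1R,2E)-3-(4-{[tert-butyl(dimethyl)silyl]oxy}phenyl)-1-hydroxyprop-2-en-1-yl]-6,7-dimethoxy-1,2,3,4-tetrahydronaphthalen-2-ol
Conditions: NaAlH2(OCH2CH2OCH3)2 (4 equiv), THF, 0 °C to rt; then aq. KNaC4H4O6
Reagents that add atoms: none
Why: The aluminate formed at the propargylic hydroxyl delivers hydride to the proximal alkyne carbon while aluminium ends on the distal carbon anti to it (trans-hydroalumination of a propargylic alcohol), so protonolysis should give the E allylic alcohol with the C1' configuration untouched (its descriptor changes from S to R only through the priority rules).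

**Step 8**
Reactants: 12 (1S,2R)-1-[(1R,2E)-3-(4-{[tert-butyl(dimethyl)silyl]oxy}phenyl)-1-hydroxyprop-2-en-1-yl]-6,7-dimethoxy-1,2,3,4-tetrahydronaphthalen-2-ol
Product: 13 (1S,2R)-1-[(1R,2E)-1-hydroxy-3-(4-hydroxyphenyl)prop-2-en-1-yl]-6,7-dimethoxy-1,2,3,4-tetrahydronaphthalen-2-ol
Conditions: Bu4NF (1.1 equiv), AcOH (1.1 equiv), THF, 0 °C
Reagents that add atoms: none
Why: Fluoride attacks silicon of the aryl silyl ether (fluoride-mediated desilylation), and the acetic acid buffer keeps the medium near neutral so that the 4-hydroxycinnamyl alcohol unit should not ionise towards a quinone methide.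

**Compound list**

1 | 5,6-dimethoxy-2,3-dihydro-1H-inden-1-one | COc1cc2c(cc1OC)C(=O)CC2 | starting material
2 | 1,4-bis(trimethylsilyl)buta-1,3-diyne | C[Si](C)(C)C#CC#C[Si](C)(C)C | starting material
3 | lithium 4-(trimethylsilyl)buta-1,3-diyn-1-ide | [Li]C#CC#C[Si](C)(C)C | intermediate (not isolated)
4 | rac-5,6-dimethoxy-1-[4-(trimethylsilyl)buta-1,3-diyn-1-yl]-2,3-dihydro-1H-inden-1-ol | COc1cc2c(cc1OC)C(O)(CC2)C#CC#C[Si](C)(C)C | intermediate
5 | rac-5,6-dimethoxy-1-[(1E)-4-(trimethylsilyl)but-1-en-3-yn-1-yl]-2,3-dihydro-1H-inden-1-ol | COc1cc2c(cc1OC)C(O)(CC2)/C=C/C#C[Si](C)(C)C | intermediate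
6 | 5,6-dimethoxy-1-{(2S,3R)-3-[(trimethylsilyl)ethynyl]oxiran-2-yl}-2,3-dihydro-1H-inden-1-ol (both carbinol epimers) | COc1cc2c(cc1OC)C(O)(CC2)[C@H]1O[C@@H]1C#C[Si](C)(C)C | intermediate
7 | (1R)-1-[(1S)-1-hydroxy-3-(trimethylsilyl)prop-2-yn-1-yl]-6,7-dimethoxy-3,4-dihydronaphthalen-2(1H)-one | COc1cc2c(cc1OC)[C@H]([C@H](O)C#C[Si](C)(C)C)C(=O)CC2 | intermediate (not isolated)
8 | (1S)-1-[(1S,2R)-2-hydroxy-6,7-dimethoxy-1,2,3,4-tetrahydronaphthalen-1-yl]-3-(trimethylsilyl)prop-2-yn-1-yl 2-methylpropanoate | COc1cc2c(cc1OC)[C@H]([C@H](OC(=O)C(C)C)C#C[Si](C)(C)C)[C@H](O)CC2 | intermediate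
9 | (1S,2R)-1-[(1S)-1-hydroxyprop-2-yn-1-yl]-6,7-dimethoxy-1,2,3,4-tetrahydronaphthalen-2-ol | COc1cc2c(cc1OC)[C@H]([C@H](O)C#C)[C@H](O)CC2 | intermediate
10 | tert-butyl(4-iodophenoxy)dimethylsilane | CC(C)(C)[Si](C)(C)Oc1ccc(I)cc1 | starting material
11 | (1S,2R)-1-[(1S)-3-(4-{[tert-butyl(dimethyl)silyl]oxy}phenyl)-1-hydroxyprop-2-yn-1-yl]-6,7-dimethoxy-1,2,3,4-tetrahydronaphthalen-2-ol | COc1cc2c(cc1OC)[C@H]([C@H](O)C#Cc1ccc(O[Si](C)(C)C(C)(C)C)cc1)[C@H](O)CC2 | intermediate
12 | (1S,2R)-1-[(1R,2E)-3-(4-{[tert-butyl(dimethyl)silyl]oxy}phenyl)-1-hydroxyprop-2-en-1-yl]-6,7-dimethoxy-1,2,3,4-tetrahydronaphthalen-2-ol | COc1cc2c(cc1OC)[C@H]([C@H](O)/C=C/c1ccc(O[Si](C)(C)C(C)(C)C)cc1)[C@H](O)CC2 | intermediate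
13 | (1S,2R)-1-[(1R,2E)-1-hydroxy-3-(4-hydroxyphenyl)prop-2-en-1-yl]-6,7-dimethoxy-1,2,3,4-tetrahydronaphthalen-2-ol | COc1cc2c(cc1OC)[C@H]([C@H](O)/C=C/c1ccc(O)cc1)[C@H](O)CC2 | target

**Step count and risks**

Total steps: 8. Longest linear sequence: 8 steps (1 to 13).

Steps most likely to fail:

Step 4. The epoxide may open at the propargylic carbon or be opened by iodide before the aryl shift starts. The samarium aldolate may also undergo retro-aldol cleavage or epimerise at the acidic C1 before the hydride transfer. The fallback separates the two events and drives the shift from a silyl ether at low temperature: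
- From 6, silylation with N-(trimethylsilyl)imidazole would give the tertiary trimethylsilyl ether F1.
- BF3·OEt2 in CH2Cl2 at −78 °C (Suzuki–Tsuchihashi rearrangement of an epoxy silyl ether, the silyloxy group pushing the aryl shift) would give the β-hydroxy ketone 7, now isolated cold.
- Me4NBH(OAc)3 in MeCN–AcOH at −30 °C (Evans–Saksena anti reduction by intramolecular hydride delivery) would give the silylalkynyl diol F2.
- K2CO3 in MeOH would remove the alkynyl silyl group, and the route is rejoined at 9.

Step 3. Oxygen transfer may be slow and facial selectivity eroded next to the fully substituted carbinol carbon, the ketone catalyst may decompose faster than it epoxidises, or the product may rearrange prematurely under traces of acid on isolation. The fallback is a hydroxyl-directed asymmetric epoxidation from 5 with WO2(acac)2, a C2-symmetric chiral bishydroxamic acid ligand and aqueous H2O2 in CH2Cl2 at rt. This is a metal-peroxo oxygen transfer in which the tertiary hydroxyl binds the hexavalent tungsten centre and so becomes the handle instead of the obstacle. The ligand antipode is chosen to deliver the (2S,3R) epoxide; should the two carbinol enantiomers of 5 react at different rates, the reaction is stopped at partial conversion as a kinetic resolution. It returns to the route at 6 and makes no new compound.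

Step 7. The aryl silyl ether may be lost to the hydride, after which hydroalumination may stall on the phenoxide-bearing, electron-rich aryl alkyne; over-reduction is also possible. The fallback forms the aryl–alkenyl bond on an alkene of fixed geometry and bypasses steps 6 and 7:
- From 9, Bu3SnH with catalytic Pd(PPh3)2Cl2 in THF at 0 °C (syn hydrostannation of the terminal alkyne, tin at the unhindered terminus) would give the (E)-vinylstannane F3.
- Stille coupling of F3 with 10 (Pd(PPh3)4, CuI, DMF, 40 °C) would give 12 with retention of the E geometry, and step 8 follows.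

**Further compounds**

F1 | step 4 | 5,6-dimethoxy-1-[(trimethylsilyl)oxy]-1-{(2S,3R)-3-[(trimethylsilyl)ethynyl]oxiran-2-yl}-2,3-dihydro-1H-indene (both epimers at C1 of the indane) | COc1cc2c(cc1OC)C(O[Si](C)(C)C)(CC2)[C@H]1O[C@@H]1C#C[Si](C)(C)C
F2 | step 4 | (1S,2R)-1-[(1S)-1-hydroxy-3-(trimethylsilyl)prop-2-yn-1-yl]-6,7-dimethoxy-1,2,3,4-tetrahydronaphthalen-2-ol | COc1cc2c(cc1OC)[C@H]([C@H](O)C#C[Si](C)(C)C)[C@H](O)CC2
F0 | step 3 | none | none
F3 | step 7 | (1S,2R)-1-[(1S,2E)-1-hydroxy-3-(tributylstannyl)prop-2-en-1-yl]-6,7-dimethoxy-1,2,3,4-tetrahydronaphthalen-2-ol | COc1cc2c(cc1OC)[C@H]([C@H](O)/C=C/[Sn](CCCC)(CCCC)CCCC)[C@H](O)CC2
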